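**Plan**

- Ring numbering: C1 carbonyl, C2 chain, C3 methyl, C4 carbonyl, C5 H, C6 methoxy; chain numbered from C1' on C2. The first cut removes C1'–C2' and C3'–CH3 together: the methylene C1', held between quinone carbon C2 and the E alkene C2'=C3'(CH3), lets the target split into a quinonylmethyl chloride and the methylalumination product of a terminal C28 alkyne.
- The alkyne is cut further at C4'–C5' and C8'–C9' (propargyl–allyl bonds) and at C5'–C6' plus C7'–CH3, leading back to geranylgeraniol, two silyl-capped propynes, formaldehyde and Me3Al.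
- The chloromethylquinone is traced through its alcohol and a para-oxidation to 2-methoxy-5-methylphenol; its only free ortho carbon becomes C2, so the chain position is fixed before any quinone exists.
- Forward: C20 alcohol → C23 alkyne → C25 allylic alcohol → C28 alkyne (steps 1–5); phenol → saligenol → quinone alcohol → chloride (steps 6–8); the halves are joined last (step 9). The only ring is carried from the phenol and no ring is closed.
- There is no stereocentre. Three E alkenes come from geranylgeraniol, C6'=C7' from the syn methylalumination of step 3 and C2'=C3' from that of step 9, each carried on with retention.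

Key step: step 9

Remark on the chemistry: the chain is taken as all-E exactly as drawn, so commercial all-E geranylgeraniol serves as the C20 block; no compound of the main route contains a stereocentre.

Step 1
Reactants: 1 (2E,6E,10E)-geranylgeraniol
Product: 2 (2E,6E,10E)-1-bromo-3,7,11,15-tetramethylhexadeca-2,6,10,14-tetraene (geranylgeranyl bromide)
Conditions: PBr3 (0.4 equiv), Et2O, −10 → 0 °C; used crude
Reagents that add atoms: phosphorus tribromide, BrP(Br)Br
Why: Alcohol-to-bromide substitution with PBr3 runs through the allylic phosphite with SN2 delivery of bromide at C1, so at low temperature the primary allylic position is converted without transposition and the E alkenes are untouched.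

Step 2
Reactants: 2 geranylgeranyl bromide; 3 1-(trimethylsilyl)propyne
Product: 6 (5E,9E,13E)-6,10,14,18-tetramethylnonadeca-5,9,13,17-tetraen-1-yne, via lithiated trimethylsilylpropyne 4 (not isolated), via trimethylsilyl enyne 5 (not isolated)
Conditions: 3, n-BuLi, THF, −40 °C; then 2, −78 → −20 °C; then MeOH, K2CO3, rt
Reagents that add atoms: none
Why: Deprotonation of 3 gives a propargyl anion whose silyl cap steers SN2 alkylation of the primary allylic bromide to the propargylic carbon, and base-mediated methanolysis of the C–Si bond then frees the terminal alkyne (propargylation with a silyl-capped propargyl anion followed by protodesilylation); any allenic hydrocarbon carried along is removed one step later, when the product becomes a polar alcohol.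

Step 3
Reactants: 6 (5E,9E,13E)-6,10,14,18-tetramethylnonadeca-5,9,13,17-tetraen-1-yne
Product: 9 (2E,6E,10E,14E)-3,7,11,15,19-pentamethylicosa-2,6,10,14,18-pentaen-1-ol (all-E geranylfarnesol), via alkenylalane 7 (not isolated), via lithium alkenylaluminate 8 (not isolated)
Conditions: Me3Al (2 equiv), Cp2ZrCl2 (0.25 equiv), CH2Cl2, rt; volatiles removed, hexane; n-BuLi, 0 °C; (CH2O)n, THF, rt; cold dilute aq. HCl
Reagents that add atoms: trimethylaluminium, C[Al](C)C; paraformaldehyde as formaldehyde, C=O
Why: Zirconium-catalysed syn methylalumination (Negishi carboalumination) puts CH3 on the internal and aluminium on the terminal alkyne carbon, and the derived lithium aluminate transfers its alkenyl group to formaldehyde with retention, so the new 2E allylic alcohol forms while the isolated trisubstituted alkenes stay inert.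

Step 4
Reactants: 9 all-E geranylfarnesol
Product: 10 (2E,6E,10E,14E)-1-bromo-3,7,11,15,19-pentamethylicosa-2,6,10,14,18-pentaene (geranylfarnesyl bromide)
Conditions: PBr3 (0.4 equiv), Et2O, −10 → 0 °C; used crude
Reagents that add atoms: phosphorus tribromide, BrP(Br)Br
Why: The same PBr3 alcohol-to-bromide substitution as in step 1 should convert the primary allylic alcohol with SN2 delivery of bromide and no change of alkene geometry.

Step 5
Reactants: 10 geranylfarnesyl bromide; 11 1-(triisopropylsilyl)propyne
Product: 14 (5E,9E,13E,17E)-6,10,14,18,22-pentamethyltricosa-5,9,13,17,21-pentaen-1-yne, via lithiated triisopropylsilylpropyne 12 (not isolated), via triisopropylsilyl enyne 13 (not isolated)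
Conditions: 11, n-BuLi, THF, −20 °C; then 10, −78 → −20 °C; then n-Bu4NF (1 M in wet THF, 1.5 equiv), 0 °C → rt
Reagents that add atoms: none
Why: The lithium derivative of 11 alkylates the primary allylic bromide by SN2 at its propargylic carbon only, because the bulky triisopropylsilyl group shields the allenyl terminus, and fluoride then cleaves the alkynyl C–Si bond (propargylation with a silyl-capped propargyl anion followed by fluoride protodesilylation); the bulkier cap is chosen here because 14 enters the key step directly and must be free of allenic isomers, and the 5E alkene is inherited unchanged from 10.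

Step 6
Reactants: 15 2-methoxy-5-methylphenol
Product: 17 2-(hydroxymethyl)-6-methoxy-3-methylphenol, via benzodioxaborinine 16 (not isolated)
Conditions: PhB(OH)2 (1.1 equiv), (CH2O)n, EtCO2H (cat.), toluene, reflux, Dean–Stark; then 30% aq. H2O2, THF, 0 °C → rt
Reagents that add atoms: paraformaldehyde as formaldehyde, C=O
Why: Phenylboronic acid esterifies the phenol and delivers formaldehyde through a six-membered transition state to the only free ortho carbon (boron-templated ortho-hydroxymethylation), the cyclic boronate blocks a second condensation, and oxidative cleavage of the B–C and B–O bonds releases the saligenol with the para position untouched.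

Step 7
Reactants: 17 2-(hydroxymethyl)-6-methoxy-3-methylphenol
Product: 18 2-(hydroxymethyl)-6-methoxy-3-methyl-1,4-benzoquinone
Conditions: Co(salen) [N,N'-ethylenebis(salicylideneiminato)cobalt, divalent cobalt] (5 mol %), O2 (1 atm), MeCN, rt
Reagents that add atoms: dioxygen, O=O
Why: The cobalt–dioxygen adduct abstracts the phenolic hydrogen and oxygenates the free para carbon of this 2,3,6-trisubstituted phenol, the substitution pattern for which Co(salen)-catalysed aerobic phenol oxidation to para-quinones is most reliable.

Step 8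
Reactants: 18 2-(hydroxymethyl)-6-methoxy-3-methyl-1,4-benzoquinone
Product: 19 2-(chloromethyl)-6-methoxy-3-methyl-1,4-benzoquinone
Conditions: SOCl2 (1.5 equiv), DMF (cat.), CH2Cl2, 0 °C
Reagents that add atoms: thionyl chloride, ClS(Cl)=O
Why: Deoxychlorination of the primary quinonylmethyl alcohol through its chlorosulfite should proceed at 0 °C, where the electron-poor quinone ring is not attacked by the reagent.

Step 9
Reactants: 14 (5E,9E,13E,17E)-6,10,14,18,22-pentamethyltricosa-5,9,13,17,21-pentaen-1-yne; 19 2-(chloromethyl)-6-methoxy-3-methyl-1,4-benzoquinone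
Product: 21 2-[(2E,6E,10E,14E,18E)-3,7,11,15,19,23-hexamethyltetracosa-2,6,10,14,18,22-hexaen-1-yl]-6-methoxy-3-methyl-1,4-benzoquinone (target), via alkenylalane 20 (not isolated)
Conditions: 14, Me3Al (2 equiv), Cp2ZrCl2 (0.25 equiv), ClCH2CH2Cl, rt; volatiles removed, hexane extract, THF; then 19, NiCl2(PPh3)2 (5 mol %) pre-reduced with n-BuLi (10 mol %) to zerovalent nickel, THF, −20 → 0 °C; cold dilute aq. HCl, SiO2
Reagents that add atoms: trimethylaluminium, C[Al](C)C
Why: Cp2ZrCl2-activated Me3Al adds CH3 and aluminium syn across the terminal alkyne of 14, CH3 to the internal carbon (future C3') and aluminium to the terminal carbon (future C2'), giving the E-alkenylalane 20; zerovalent nickel then inserts into the activated C1'–Cl bond of 19, the alkenyl group passes from aluminium to nickel with retention, and reductive elimination forms C1'–C2'. The closest known reaction type is Negishi carboalumination followed by nickel-catalysed cross-coupling of alkenylalanes with benzylic chlorides and with chloromethylated para-quinones. No ring is closed and no stereocentre is created; the only stereochemical element, the E geometry of C2'=C3', is set by the syn addition and kept by the stereoretentive transmetalation. The step needs methyl delivery to the internal alkyne carbon, which the unbranched terminal alkyne secures, and inertness of the five trisubstituted alkenes, which do not react with the zirconium–aluminium reagent. It also needs attack at CH2Cl and not at the quinone carbonyls or C5, which is secured by stripping excess Me3Al before 19 is added, by the mild nucleophilicity of the alkenylalane and by fast oxidative addition into the quinonylmethyl C–Cl bond at −20 °C.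

**Compound list**

1 | (2E,6E,10E)-geranylgeraniol, (2E,6E,10E)-3,7,11,15-tetramethylhexadeca-2,6,10,14-tetraen-1-ol | OC/C=C(\C)CC/C=C(\C)CC/C=C(\C)CCC=C(C)C | starting material
2 | (2E,6E,10E)-1-bromo-3,7,11,15-tetramethylhexadeca-2,6,10,14-tetraene | BrC/C=C(\C)CC/C=C(\C)CC/C=C(\C)CCC=C(C)C | intermediate
3 | 1-(trimethylsilyl)propyne | CC#C[Si](C)(C)C | starting material
4 | 3-lithio-1-(trimethylsilyl)propyne | [Li]CC#C[Si](C)(C)C | intermediate (not isolated)
5 | trimethyl[(5E,9E,13E)-6,10,14,18-tetramethylnonadeca-5,9,13,17-tetraen-1-yn-1-yl]silane | C[Si](C)(C)C#CCC/C=C(\C)CC/C=C(\C)CC/C=C(\C)CCC=C(C)C | intermediate (not isolated)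
6 | (5E,9E,13E)-6,10,14,18-tetramethylnonadeca-5,9,13,17-tetraen-1-yne | C#CCC/C=C(\C)CC/C=C(\C)CC/C=C(\C)CCC=C(C)C | intermediate
7 | dimethyl[(1E,5E,9E,13E)-2,6,10,14,18-pentamethylnonadeca-1,5,9,13,17-pentaen-1-yl]alane | C[Al](C)/C=C(\C)CC/C=C(\C)CC/C=C(\C)CCC=C(C)C | intermediate (not isolated)
8 | lithium butyldimethyl[(1E,5E,9E,13E)-2,6,10,14,18-pentamethylnonadeca-1,5,9,13,17-pentaen-1-yl]aluminate | [Li+].CCCC[Al-](C)(C)/C=C(\C)CC/C=C(\C)CC/C=C(\C)CCC=C(C)C | intermediate (not isolated)
9 | (2E,6E,10E,14E)-3,7,11,15,19-pentamethylicosa-2,6,10,14,18-pentaen-1-ol (all-E geranylfarnesol) | OC/C=C(\C)CC/C=C(\C)CC/C=C(\C)CC/C=C(\C)CCC=C(C)C | intermediate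
10 | (2E,6E,10E,14E)-1-bromo-3,7,11,15,19-pentamethylicosa-2,6,10,14,18-pentaene | BrC/C=C(\C)CC/C=C(\C)CC/C=C(\C)CC/C=C(\C)CCC=C(C)C | intermediate
11 | 1-(triisopropylsilyl)propyne | CC#C[Si](C(C)C)(C(C)C)C(C)C | starting material
12 | 3-lithio-1-(triisopropylsilyl)propyne | [Li]CC#C[Si](C(C)C)(C(C)C)C(C)C | intermediate (not isolated)
13 | triisopropyl[(5E,9E,13E,17E)-6,10,14,18,22-pentamethyltricosa-5,9,13,17,21-pentaen-1-yn-1-yl]silane | CC(C)[Si](C(C)C)(C(C)C)C#CCC/C=C(\C)CC/C=C(\C)CC/C=C(\C)CC/C=C(\C)CCC=C(C)C | intermediate (not isolated)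
14 | (5E,9E,13E,17E)-6,10,14,18,22-pentamethyltricosa-5,9,13,17,21-pentaen-1-yne | C#CCC/C=C(\C)CC/C=C(\C)CC/C=C(\C)CC/C=C(\C)CCC=C(C)C | intermediate
15 | 2-methoxy-5-methylphenol | COc1ccc(C)cc1O | starting material
16 | 8-methoxy-5-methyl-2-phenyl-4H-1,3,2-benzodioxaborinine | COc1ccc(C)c2COB(c3ccccc3)Oc12 | intermediate (not isolated)
17 | 2-(hydroxymethyl)-6-methoxy-3-methylphenol | COc1ccc(C)c(CO)c1O | intermediate
18 | 2-(hydroxymethyl)-6-methoxy-3-methyl-1,4-benzoquinone | COC1=CC(=O)C(C)=C(CO)C1=O | intermediate
19 | 2-(chloromethyl)-6-methoxy-3-methyl-1,4-benzoquinone | COC1=CC(=O)C(C)=C(CCl)C1=O | intermediate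
20 | dimethyl[(1E,5E,9E,13E,17E)-2,6,10,14,18,22-hexamethyltricosa-1,5,9,13,17,21-hexaen-1-yl]alane | C[Al](C)/C=C(\C)CC/C=C(\C)CC/C=C(\C)CC/C=C(\C)CC/C=C(\C)CCC=C(C)C | intermediate (not isolated)
21 | 2-[(2E,6E,10E,14E,18E)-3,7,11,15,19,23-hexamethyltetracosa-2,6,10,14,18,22-hexaen-1-yl]-6-methoxy-3-methyl-1,4-benzoquinone | COC1=CC(=O)C(C)=C(C/C=C(\C)CC/C=C(\C)CC/C=C(\C)CC/C=C(\C)CC/C=C(\C)CCC=C(C)C)C1=O | target

**Step count and risks**

Total step count: 9. Longest linear sequence: 6 steps (steps 1, 2, 3, 4, 5 and 9, from 1 to 21); the quinone branch (steps 6–8) joins in step 9.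

The step most likely to fail is step 9. Electron transfer from the alkenylalane or from low-valent nickel to the quinone, or addition of alkenyl or residual methyl groups to C1=O, C4=O or the unsubstituted C5, may consume 19 faster than nickel inserts into its C–Cl bond. The fallback moves the oxidation behind the coupling. It sets out from 17, which is sulfonylated selectively at the phenol (TsCl, K2CO3, acetone, rt) to 2-(hydroxymethyl)-6-methoxy-3-methylphenyl 4-methylbenzenesulfonate F1. This is converted (MsCl, LiCl, 2,4,6-collidine, DMF, 0 °C) into 2-(chloromethyl)-6-methoxy-3-methylphenyl 4-methylbenzenesulfonate F2. Alkenylalane 20, made from 14 as in step 9, is coupled with F2 under the same zerovalent nickel catalyst from NiCl2(PPh3)2 and n-BuLi in THF to give the hexaprenyl aryl tosylate F3. Hydrolysis of the sulfonate (KOH, EtOH/THF, reflux) should give 2-hexaprenyl-6-methoxy-3-methylphenol F4, and Co(salen)/O2 in MeCN then oxidises its free para position, so the route is rejoined at 21.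

The second risk is step 7. The phenoxyl radical next to a free benzylic hydroxyl may lose water to an ortho-quinone methide and oligomerise, or the saligenol may chelate and deactivate cobalt, so that oxygenation at the para carbon stalls. The fallback replaces the radical oxygenation by ionic para-amination followed by oxidation. It sets out from 17, which is coupled in aq. NaOH at 0 °C with 4-diazoniobenzenesulfonate F5 (from sulfanilic acid, NaNO2 and aq. HCl at 0 °C) to give sodium 4-{(E)-[4-hydroxy-3-(hydroxymethyl)-5-methoxy-2-methylphenyl]diazenyl}benzenesulfonate F6. Reductive cleavage of the azo bond (Na2S2O4, H2O, 50 °C) should give 4-amino-2-(hydroxymethyl)-6-methoxy-3-methylphenol F7, and FeCl3 in dilute aq. HCl at 0 °C oxidises and hydrolyses it, returning to the route at 18.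

The third risk is step 5, run on the costliest chain intermediate. The bulky silyl cap closes the allenyl pathway, but the hard organolithium may still undergo lithium–bromine exchange with the allylic bromide followed by Wurtz-type dimerisation, or attack in an SN2' sense at C3, and fluoride in the same pot may leave part of the silyl alkyne uncleaved. Branched or dimeric hydrocarbons are hard to remove at C28. The fallback replaces the organolithium by a soft enolate and builds the alkyne from a methyl ketone. It sets out from 10, which alkylates ethyl acetoacetate (NaOEt, EtOH, 0 °C → rt) to ethyl (4E,8E,12E,16E)-2-acetyl-5,9,13,17,21-pentamethyldocosa-4,8,12,16,20-pentaenoate F8. Saponification and decarboxylation (NaOH, aq. EtOH, then acidification and warming) should give (5E,9E,13E,17E)-6,10,14,18,22-pentamethyltricosa-5,9,13,17,21-pentaen-2-one F9. Kinetic enolisation at the methyl group and O-phosphorylation (LiN(i-Pr)2, THF, −78 °C, then ClP(O)(OEt)2) give diethyl (5E,9E,13E,17E)-6,10,14,18,22-pentamethyltricosa-1,5,9,13,17,21-hexaen-2-yl phosphate F10. Elimination with LiN(i-Pr)2 (2.2 equiv, THF, −78 °C → rt, aqueous quench) returns to the route at 14.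

**Further compounds**

F1 | step 9 | 2-(hydroxymethyl)-6-methoxy-3-methylphenyl 4-methylbenzenesulfonate | COc1ccc(C)c(CO)c1OS(=O)(=O)c1ccc(C)cc1
F2 | step 9 | 2-(chloromethyl)-6-methoxy-3-methylphenyl 4-methylbenzenesulfonate | COc1ccc(C)c(CCl)c1OS(=O)(=O)c1ccc(C)cc1
F3 | step 9 | 2-[(2E,6E,10E,14E,18E)-3,7,11,15,19,23-hexamethyltetracosa-2,6,10,14,18,22-hexaen-1-yl]-6-methoxy-3-methylphenyl 4-methylbenzenesulfonate | COc1ccc(C)c(C/C=C(\C)CC/C=C(\C)CC/C=C(\C)CC/C=C(\C)CC/C=C(\C)CCC=C(C)C)c1OS(=O)(=O)c1ccc(C)cc1
F4 | step 9 | 2-[(2E,6E,10E,14E,18E)-3,7,11,15,19,23-hexamethyltetracosa-2,6,10,14,18,22-hexaen-1-yl]-6-methoxy-3-methylphenol | COc1ccc(C)c(C/C=C(\C)CC/C=C(\C)CC/C=C(\C)CC/C=C(\C)CC/C=C(\C)CCC=C(C)C)c1O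
F5 | step 7 | 4-diazoniobenzenesulfonate | [O-]S(=O)(=O)c1ccc(cc1)[N+]#N
F6 | step 7 | sodium 4-{(E)-[4-hydroxy-3-(hydroxymethyl)-5-methoxy-2-methylphenyl]diazenyl}benzenesulfonate | COc1cc(/N=N/c2ccc(cc2)S(=O)(=O)[O-])c(C)c(CO)c1O.[Na+]
F7 | step 7 | 4-amino-2-(hydroxymethyl)-6-methoxy-3-methylphenol | COc1cc(N)c(C)c(CO)c1O
F8 | step 5 | ethyl (4E,8E,12E,16E)-2-acetyl-5,9,13,17,21-pentamethyldocosa-4,8,12,16,20-pentaenoate (racemic at C2) | CCOC(=O)C(C(C)=O)C/C=C(\C)CC/C=C(\C)CC/C=C(\C)CC/C=C(\C)CCC=C(C)C
F9 | step 5 | (5E,9E,13E,17E)-6,10,14,18,22-pentamethyltricosa-5,9,13,17,21-pentaen-2-one | CC(=O)CC/C=C(\C)CC/C=C(\C)CC/C=C(\C)CC/C=C(\C)CCC=C(C)C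
F10 | step 5 | diethyl (5E,9E,13E,17E)-6,10,14,18,22-pentamethyltricosa-1,5,9,13,17,21-hexaen-2-yl phosphate | C=C(OP(=O)(OCC)OCC)CC/C=C(\C)CC/C=C(\C)CC/C=C(\C)CC/C=C(\C)CCC=C(C)C
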